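At 6.0 h, the time of reading, the flasks beta, gamma and delta differ in temperature and in nothing else, so I ask how long target survives at each temperature.

| flask | substrate | first nucleophile | second nucleophile | temperature | remark | time |
|---|---|---|---|---|---|---|
| alder | 5 mM | 30 mM | 12 mM | 28 °C | run made earlier |  |
| maple | 20 mM | 30 mM | 12 mM | 44 °C | run made earlier |  |
| beta | 10 mM | 30.0 mM | 12.0 mM | 35 °C |  | 6.0 h |
| gamma | 10 mM | 30.0 mM | 12.0 mM | 50 °C |  | 6.0 h |
| delta | 10 mM | 30.0 mM | 12.0 mM | 20 °C |  | 6.0 h |

- alder (time / h: target / %, substrate / %): 0.250: 7.9, 77.0; 0.667: 21.7, 50.3; 1.50: 41.1, 22.1; 4.00: 33.2, 1.5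
- maple (time / h: target / %, substrate / %): 0.500: 52.0, 0.9; 1.33: 33.1, 0; 1.50: 30.2, 0.5; 2.50: 21.8, 0

(each reading ± 0.5 percentage points)

- the earlier runs were read with a standard deviation of 0.5 percentage points

* which flask leads in amount of target, in percent of the substrate charged ("all alike" within 1.5 percentage points) (beta / gamma / delta / all alike)
* how much target is there at the end, in percent of the substrate charged: beta
* how much target is there at the end, in percent of the substrate charged: gamma
* how much target is there at the end, in percent of the substrate charged: delta

Substrate in the alder run falls with a first-order constant of 1.01 h⁻¹. The maple reading of 0.9% gives about 9.42 h⁻¹, a rough value so close to the scatter. Together they give an activation energy of 111 kJ mol⁻¹, so I expect 0.300 h⁻¹ in delta and 2.76 h⁻¹ in beta.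

In the maple run I take first nucleophile to be in no excess over target: its charge less the substrate charge is 10.0 mM, against 10.4 mM of target at 0.500 h. I therefore read maple as second-order with two like concentrations, the reciprocal of c(target) rising with a constant of 66.6 L mol⁻¹ h⁻¹. In the alder run, counting the substrate spent after 1.50 h as target, the balance gives a loss of 0.307 h⁻¹. Alder alone I treat as pseudo-first-order in first nucleophile, taking c(first nucleophile) as its charge less the substrate charge, which gives 12.3 L mol⁻¹ h⁻¹. The two constants together give an activation energy of 83.9 kJ mol⁻¹.

My quantity is the target lifetime, one over that loss constant at the flask's temperature and c(first nucleophile): 1.90 h in beta, 10.2 h in delta and 0.416 h in gamma. The alder balance puts the share of substrate reaching target near 71.2%.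

Two extremes bracket delta. If substrate turned over at once, delta would hold 39.5%; if target were never lost, 59.4%. Solving the two consecutive steps gives 41.2% in delta, whose lifetime is longer than the reading time. Beta's substrate life of 0.362 h is shorter than its target lifetime, so beta stays near the sudden extreme, and I reckon 3.75% there and <0.001% in gamma. Delta leads in my reckoning.

The forecast names delta, with 11% in beta, 0.5% in gamma and 38% in delta, noting that at 20 °C “formation is slow”. The flask gives delta in the lead with 41.7%, beta 9.71% and gamma 3.34%, the last above my figure.

    substrate → intermediate (k = 0.280 min⁻¹, Ea = 103 kJ mol⁻¹)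
    first nucleophile + intermediate → target (k = 22.0 L mol⁻¹ min⁻¹, Ea = 48.0 kJ mol⁻¹)
    second nucleophile + intermediate → other capture product (k = 150 L mol⁻¹ min⁻¹, Ea = 59.0 kJ mol⁻¹)
    first nucleophile + target → over-reaction product (k = 0.660 L mol⁻¹ min⁻¹, Ea = 55.0 kJ mol⁻¹)
    target ⇌ isomer of the product (K = 0.990, k = 0.0170 min⁻¹, Ea = 99.0 kJ mol⁻¹, ΔH = −23.0 kJ mol⁻¹)
    second nucleophile → decomposed reagent (k = 0.350 min⁻¹, Ea = 79.0 kJ mol⁻¹)
    (constants at 50 °C)

In beta target is made 7.86 times faster than it is used up at 0.267 h. At 6.00 h that ratio stands at 0.111, so making has fallen behind using up. On the neighbour flask, beta left until 2.5 h, my lifetime of 1.90 h gives 23.5%, and that flask holds 29.8%. From there to the 9.71% in beta, target falls with a lifetime of 3.12 h.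

(All runs are simulated with made-up constants, noise included.)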